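**Remark on the chemistry:** the stereo SMILES of the target encodes the R configuration at the oxepine carbon (CIP order O > C(CH3)2O > CH2 > H). The side chain is therefore carried as the 3R series of 2-methylhex-5-ene-2,3-diol throughout, and every structure below was checked against this assignment.

## Structural features

The target is a tetracyclic oxepinoflavone. Ring A is a fully substituted benzene (5-OH, 6-prenyl, 7-OH, 8-prenyl) fused to the 4-pyranone ring C. Ring B (4'-hydroxyphenyl) sits on C2 and is tied back to C3 through ring D, a seven-membered oxepine made of C2, C3, CH2, CH, O, C2' and C1'. There is one stereocentre, the oxepine CH that carries the aryl ether oxygen and the 2-hydroxypropan-2-yl group (R). It has no stereogenic neighbour, so only absolute configuration has to be secured, but it lies at a hindered, neopentyl-like secondary ether carbon. The fragile groups are the two prenyl groups ortho to free phenols (acid closes them to chromans, long heating above about 200 °C isomerises them, hydrogenation and oxidants attack them), the tertiary alcohol (ionisation and dehydration) and the electron-rich phenols. The real difficulty is the hexasubstituted ring A: putting two prenyl groups on C6 and C8 of a finished 5,7-dihydroxyflavone is poorly selective. The key step exploits the fact that a 2,4-diprenylphloroglucinol has one free ring carbon (the future C4a) flanked by two equivalent hydroxyls (the future O1 and 5-OH). It also exploits the fact that C4, C3 and C2 can be preassembled as a β-ketoester inside rings B and D, so that one condensation closes ring C.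

## Logic of the disconnections

24 is traced back to 22 by cutting the two O–Si bonds (4'-O and the tertiary O). The reason is that both hydroxyls must be masked through base and heat, and silicon can be removed by fluoride alone. The gain is small in atoms but large in safety. The demand on the forward step is that no acid is used near the ortho-prenylphenols.

22 is cut at C4–C4a and O1–C2, which opens ring C and gives 15 and 19. The cut is made there because 19 has a single nucleophilic CH between two symmetry-equivalent hydroxyls and 15 already holds C2, C3, C4, rings B and D and the stereocentre. The gain is a convergent union in which both prenyl groups arrive already on carbon. The forward step must achieve acid-free C-acylation and cyclodehydration under heat. For that reason 15 carries a tert-butyl ester (ketene release well below the temperature a methyl ester needs) and a silylated tertiary hydroxyl (no intramolecular ketene capture, no dehydration).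

19 is cut at the two aryl C–CH2 bonds to give 16 and two molecules of 17. Both are commodity chemicals and the route is one step. The demand is to stop at the dialkyl stage and to accept a separation from under- and over-alkylated material.

15 is cut at the ring bond between the carbonyl carbon C5 and the α-carbon C4. Read backwards the ketone is a nitrile, which leads through 14 to the open-chain 13. A nitrile is chosen in place of an aryl ester because it must also survive the earlier alkoxide etherification. An aryl methyl ester would be transesterified there, and the methoxide set free would displace the fluoride. The gain is an acyclic chain. The demand is a seven-membered Thorpe–Ziegler closure and an enamine hydrolysis mild enough for the silyl ethers and the tert-butyl ester.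

13 goes back through 12 and 10 to 8 by cutting the ester C–O bond, lowering the oxidation state of C6 and removing the terminal C–O bond. The carboxyl is kept latent as a vinyl group because a free γ-hydroxy ester could not coexist with the alkoxide needed for the etherification. The demand is that the tertiary hydroxyl is silylated before C6 is oxidised, since the 1,5-hydroxy acid would otherwise close to a δ-lactone.

8 goes back to 7 (O–Si) and 7 is cut at the aryl C–O bond to give 6 and 2. Forming this bond on the aromatic carbon leaves the C–O bond of the stereocentre intact, so configuration is retained and no SN2 reaction at a neopentyl-like carbon is needed. The demands are reaction at the secondary and not the tertiary alkoxide, and survival of the silyl ether of 2.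

2 comes from 1 by an O–Si cut. 6 is cut at the two C–CH3 bonds of the carbinol carbon to give 4, and 4 at the CH2–vinyl bond to give 3. The stereocentre is taken from the chiral pool and is never a reaction centre. The demand is epoxide opening at the CH2 terminus of 3 without attack on its ester.

## Other disconnections considered

**Alternative 1:** The cut runs through ring D at C3–CH2 and at the ether O–CH.
- Forward step: the 3-iodo-2'-hydroxyflavone A1 and isoprene A2 would be joined with Pd2(dba)3, a chiral phosphoramidite and Ag2CO3. Zerovalent palladium inserts into the C3–I bond, the flavonyl–palladium species adds to the unsubstituted vinyl end of A2, and the 2'-phenoxide closes on the internal terminus of the π-allyl complex to give A3.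
- In its favour: ring D and the stereocentre would arise together, catalytically and far below the temperature of a thermal condensation. For building ring D it is better than the chosen plan in step count (eight steps lead to 15) and in mildness.
- Against it here: A3 is still far from the target. Its isopropenyl group needs Markovnikov hydration, its two benzyl ethers must leave without reducing an alkene, and C6 and C8 are bare. The two prenyl groups would therefore have to be put on a 5,7-dihydroxyflavone at the end, the poorly selective operation that the chosen plan avoids by using 19.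
- Mechanism and selectivity: the sense and level of induction in a seven-membered heteroannulation depend on the ligand, and the phenoxide can choose between two allyl termini. The chosen plan takes its configuration from 3 with no selectivity question.
- Overall: better on convergence and mildness for ring D, weaker on ring A and on certainty of configuration, and not shorter once the late operations are counted.

**Alternative 2:** The cut is at C2–C3 and at the C4–O bond of an isoxazole that stands in for the pyranone.
- Forward step: the aldoxime A4, whose ring B ether chain ends in an alkyne carrying the complete MOM-protected ring A, would be oxidised with NaOCl to the nitrile oxide A5. A5 adds across the tethered alkyne and gives the isoxazole-fused benzoxepine A6.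
- In its favour: the cycloaddition is intramolecular, so its regiochemistry is fixed by the tether. It runs near room temperature, so the prenyl groups see no heat; on this point it is better than the chosen plan. The stereocentre comes from the same kind of chiral-pool aryl ether, so the two plans are equal there.
- Against it here: ring C is not yet made. A6 needs N–O cleavage (Mo(CO)6, since hydrogenation would touch the prenyl groups), hydrolysis of the resulting enaminone, and acid-mediated removal of four MOM groups with cyclodehydration. Acid is what ortho-prenylphenols tolerate least.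
- Step economy: A4 needs a hexasubstituted ring A alkyne, which makes the route linear and several steps longer.
- Overall: a mechanistically secure ring D closure, paid for with more steps and acid at the end. The chosen plan uses heat but no acid.

**Alternative 3:** The cut is at C6–CH2 and C8–CH2.
- Forward step: heating the 5,7-bis(allyl) ether A7 would move both allyl groups from oxygen to carbon by aromatic Claisen shifts and give A8.
- In its favour: both carbon substituents are placed at C6 and C8 with full positional control, and the statistical alkylation of 16 is avoided. On positional selectivity it is better than step 10 of the chosen plan.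
- Against it here: it forms no ring and no stereocentre, so A7 presupposes the whole tetracycle made by some other ring C synthesis. It delivers allyl and not prenyl groups, so a cross-metathesis with 2-methylbut-2-ene must follow. Allylating the chelated 5-OH is sluggish, and the MOM group of A8 needs acid at the end.
- Thermal load: about 200 °C, which is equal to that of the chosen key step, not lower.
- Overall: at least three operations longer. It is kept as the reserve if 19 does not survive the condensation.

Key step: step 11

## Route

Step 1
Reactants: 1 2-fluoro-4-hydroxybenzonitrile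
Product: 2 2-fluoro-4-[(triisopropylsilyl)oxy]benzonitrile
Conditions: TIPSCl, imidazole, DMF, rt
Reagents that add atoms: triisopropylsilyl chloride, CC(C)[Si](Cl)(C(C)C)C(C)C
Why: Silylation of an acidic phenol with a silyl chloride and imidazole; the bulky triisopropylsilyl group is chosen to resist the hindered alkoxide and enolate bases used later and to fall to fluoride at the end.

Step 2
Reactants: 3 methyl (2R)-oxirane-2-carboxylate (methyl (R)-glycidate)
Product: 4 methyl (2R)-2-hydroxypent-4-enoate
Conditions: CH2=CHMgBr, CuI (10 mol %), THF, −78 to −40 °C; aq. NH4Cl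
Reagents that add atoms: vinylmagnesium bromide, C=C[Mg]Br
Why: Copper-catalysed Grignard opening of a terminal epoxide; the vinyl cuprate attacks the unsubstituted CH2 at low temperature faster than the Grignard reagent adds to the ester, so the stereocentre of 3 is not a reaction centre and is carried over as R.

Step 3
Reactants: 4 methyl (2R)-2-hydroxypent-4-enoate
Product: 6 (3R)-2-methylhex-5-ene-2,3-diol, via methyl ketone 5 (not isolated)
Conditions: MeMgBr (3.5 equiv), THF, 0 °C to rt; aq. NH4Cl
Reagents that add atoms: methylmagnesium bromide, C[Mg]Br
Why: Double Grignard addition to an ester through the methyl ketone; the first equivalent only deprotonates the hydroxyl, and the carbinol stereocentre is untouched (R).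

Step 4
Reactants: 6 (3R)-2-methylhex-5-ene-2,3-diol; 2 2-fluoro-4-[(triisopropylsilyl)oxy]benzonitrile
Product: 7 2-{[(3R)-2-hydroxy-2-methylhex-5-en-3-yl]oxy}-4-[(triisopropylsilyl)oxy]benzonitrile
Conditions: KN(SiMe3)2 (1.0 equiv), THF, 0 °C; then 2, 0 °C to rt
Reagents that add atoms: none
Why: Nucleophilic aromatic substitution (addition–elimination) of the fluoride ortho to the nitrile by the potassium alkoxide; the secondary alkoxide is far less hindered than the tertiary one, and a nitrile cannot be transesterified because alkoxide addition to it is reversible. The C–O bond of the stereocentre is not broken, so the configuration is retained (R).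

Step 5
Reactants: 7 2-{[(3R)-2-hydroxy-2-methylhex-5-en-3-yl]oxy}-4-[(triisopropylsilyl)oxy]benzonitrile
Product: 8 2-{[(3R)-2-[(tert-butyldimethylsilyl)oxy]-2-methylhex-5-en-3-yl]oxy}-4-[(triisopropylsilyl)oxy]benzonitrile
Conditions: TBSOTf, 2,6-lutidine, CH2Cl2, 0 °C to rt
Reagents that add atoms: tert-butyldimethylsilyl trifluoromethanesulfonate, CC(C)(C)[Si](C)(C)OS(=O)(=O)C(F)(F)F
Why: Silyl triflate and 2,6-lutidine silylate a hindered tertiary alcohol; masking it now prevents δ-lactone formation when C6 is oxidised, alkoxide interference in the ring closure, and dehydration or ketene capture in the thermal step. The tert-butyldimethylsilyl group is chosen because it survives the dilute acid of step 9.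

Step 6
Reactants: 8 2-{[(3R)-2-[(tert-butyldimethylsilyl)oxy]-2-methylhex-5-en-3-yl]oxy}-4-[(triisopropylsilyl)oxy]benzonitrile
Product: 10 2-{[(3R)-2-[(tert-butyldimethylsilyl)oxy]-6-hydroxy-2-methylhexan-3-yl]oxy}-4-[(triisopropylsilyl)oxy]benzonitrile, via B-alkyl-9-BBN adduct 9 (not isolated)
Conditions: 9-BBN, THF, 0 °C to rt; then NaBO3·4H2O, H2O, rt
Reagents that add atoms: sodium perborate tetrahydrate (NaBO3·4H2O), [Na+].[O-]OB=O
Why: Hydroboration–oxidation; the bulky borane adds to the terminal alkene in the anti-Markovnikov sense and reduces an aryl nitrile only very slowly, and perborate oxidises the C–B bonds without cleaving the aryl silyl ether.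

Step 7
Reactants: 10 2-{[(3R)-2-[(tert-butyldimethylsilyl)oxy]-6-hydroxy-2-methylhexan-3-yl]oxy}-4-[(triisopropylsilyl)oxy]benzonitrile
Product: 12 (4R)-5-[(tert-butyldimethylsilyl)oxy]-4-{2-cyano-5-[(triisopropylsilyl)oxy]phenoxy}-5-methylhexanoic acid, via aldehyde 11 (not isolated)
Conditions: TEMPO (20 mol %), PhI(OAc)2, MeCN/H2O, rt
Reagents that add atoms: water, O
Why: Nitroxyl-catalysed oxidation of a primary alcohol to the carboxylic acid through the aldehyde hydrate, with PhI(OAc)2 as terminal oxidant; silyl ethers, nitrile and the arene are inert under these near-neutral conditions.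

Step 8
Reactants: 12 (4R)-5-[(tert-butyldimethylsilyl)oxy]-4-{2-cyano-5-[(triisopropylsilyl)oxy]phenoxy}-5-methylhexanoic acid
Product: 13 tert-butyl (4R)-5-[(tert-butyldimethylsilyl)oxy]-4-{2-cyano-5-[(triisopropylsilyl)oxy]phenoxy}-5-methylhexanoate
Conditions: Cl3CC(=NH)OtBu, cyclohexane/CH2Cl2, rt
Reagents that add atoms: tert-butyl 2,2,2-trichloroacetimidate, CC(C)(C)OC(=N)C(Cl)(Cl)Cl
Why: tert-Butyl esterification with the trichloroacetimidate, in which the carboxylic acid itself activates the imidate and no added acid is needed. A tert-butyl ester cannot self-condense in the next step and later releases tert-butanol thermally at a much lower temperature than a methyl ester.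

Step 9
Reactants: 13 tert-butyl (4R)-5-[(tert-butyldimethylsilyl)oxy]-4-{2-cyano-5-[(triisopropylsilyl)oxy]phenoxy}-5-methylhexanoate
Product: 15 tert-butyl (2R)-2-{2-[(tert-butyldimethylsilyl)oxy]propan-2-yl}-5-oxo-8-[(triisopropylsilyl)oxy]-2,3,4,5-tetrahydro-1-benzoxepine-4-carboxylate (C4 epimers and enol form), via cyclic enamino ester 14 (not isolated)
Conditions: KOtBu, THF, 0 °C to rt; then 1 M HCl, THF, rt
Reagents that add atoms: water, O
Why: Thorpe–Ziegler cyclisation; the ester enolate adds to the ortho nitrile (7-exo-dig) and tautomerisation to the conjugated enamino ester anion drives the closure. Dilute aqueous acid then hydrolyses the primary enamine to the ketone while the tert-butyl ester and the hindered silyl ethers survive. The R centre is remote from the enolate, and the new C4 centre is epimerisable and is lost in step 11.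

Step 10
Reactants: 16 phloroglucinol (benzene-1,3,5-triol); 17 prenyl bromide (1-bromo-3-methylbut-2-ene)
Product: 19 2,4-bis(3-methylbut-2-en-1-yl)benzene-1,3,5-triol (2,4-diprenylphloroglucinol), via 2-prenylphloroglucinol 18 (not isolated)
Conditions: 17 (2.0 equiv), aq. KOH, 0 °C to rt
Reagents that add atoms: none
Why: C-Alkylation of the phloroglucinol anion by an allylic bromide, favoured over O-alkylation in water. Any two ring carbons are equivalent by symmetry, so only one aromatic dialkyl isomer exists, and it should be separable from mono- and trialkylated material.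

Step 11
Reactants: 15 tert-butyl (2R)-2-{2-[(tert-butyldimethylsilyl)oxy]propan-2-yl}-5-oxo-8-[(triisopropylsilyl)oxy]-2,3,4,5-tetrahydro-1-benzoxepine-4-carboxylate; 19 2,4-bis(3-methylbut-2-en-1-yl)benzene-1,3,5-triol (1.5 equiv)
Product: 22 4'-O-triisopropylsilyl tertiary-O-tert-butyldimethylsilyl ether of the target (ring C closed; 5-OH and 7-OH free; 6,8-diprenyl), via α-oxoketene 20 (not isolated), via C-acyl triketone 21 (not isolated)
Conditions: Ph2O, 180 °C, argon stream (tert-butanol and water swept out)
Reagents that add atoms: none
Why: Mentzer pyrone synthesis, the thermal condensation of a phloroglucinol with a β-ketoester. Above about 150 °C the tert-butyl ester of 15 should lose tert-butanol in a six-centre elimination to give α-oxoketene 20; its capture by any hydroxyl of 19 gives aryl esters that revert to 20 at this temperature, whereas attack by the single free, doubly ortho-activated ring carbon gives the C-acyl compound 21 irreversibly and creates C4–C4a. One of the two hydroxyls flanking that carbon then adds to the ring B ketone (6-exo-trig) and water is lost, which forms O1–C2 and closes ring C as the 4-pyranone; the other flanking hydroxyl becomes the chelated 5-OH. No stereocentre is formed: the C4 centre of 15 becomes sp2, and the R centre, γ to the ketone with no leaving group β to an acidic position, can neither epimerise nor eliminate. The step needs C- over O-acylation (secured by the reversibility of O-acylation) and chromone rather than coumarin constitution (no acid is present, and the doubly oxygen-substituted aryl ketone in a seven-membered ring is too unreactive for Pechmann-type attack); no positional choice arises because the mirror symmetry of 19 makes the two flanking hydroxyls equivalent. The tert-butyl ester and the silylated tertiary hydroxyl should allow a temperature well below that of a methyl ester melt, which protects the ortho-prenylphenol units from thermal isomerisation and excludes intramolecular capture of the ketene.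

Step 12
Reactants: 22 4'-O-triisopropylsilyl tertiary-O-tert-butyldimethylsilyl ether of the target
Product: 24 target CNP0328977.2 ((R)-5,7,4'-trihydroxy-6,8-diprenylflavone bridged from C3 to the 2'-oxygen by CH2–CH[C(CH3)2OH]), via mono-desilylated phenol 23 (not isolated)
Conditions: Bu4NF (excess), THF, rt to 45 °C
Reagents that add atoms: none
Why: Fluoride-induced Si–O cleavage; the aryl silyl ether should go at once and the tertiary silyl ether on gentle warming. No acid is used, so the ortho-prenylphenols, the tertiary alcohol and the stereocentre are left alone.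

## Compound list

1 | 2-fluoro-4-hydroxybenzonitrile | N#Cc1ccc(O)cc1F | starting material
2 | 2-fluoro-4-[(triisopropylsilyl)oxy]benzonitrile | N#Cc1ccc(O[Si](C(C)C)(C(C)C)C(C)C)cc1F | intermediate
3 | methyl (2R)-oxirane-2-carboxylate | COC(=O)[C@H]1CO1 | starting material
4 | methyl (2R)-2-hydroxypent-4-enoate | COC(=O)[C@H](O)CC=C | intermediate
5 | (3R)-3-hydroxyhex-5-en-2-one (as its magnesium alkoxide) | CC(=O)[C@H](O)CC=C | intermediate
6 | (3R)-2-methylhex-5-ene-2,3-diol | CC(C)(O)[C@H](O)CC=C | intermediate
7 | 2-{[(3R)-2-hydroxy-2-methylhex-5-en-3-yl]oxy}-4-[(triisopropylsilyl)oxy]benzonitrile | C=CC[C@H](C(C)(C)O)Oc1cc(O[Si](C(C)C)(C(C)C)C(C)C)ccc1C#N | intermediate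
8 | 2-{[(3R)-2-[(tert-butyldimethylsilyl)oxy]-2-methylhex-5-en-3-yl]oxy}-4-[(triisopropylsilyl)oxy]benzonitrile | C=CC[C@H](C(C)(C)O[Si](C)(C)C(C)(C)C)Oc1cc(O[Si](C(C)C)(C(C)C)C(C)C)ccc1C#N | intermediate
9 | B-alkyl-9-borabicyclo[3.3.1]nonane adduct of 8 (boron on the terminal carbon) | C1CCC2CCCC1B2CCC[C@H](C(C)(C)O[Si](C)(C)C(C)(C)C)Oc1cc(O[Si](C(C)C)(C(C)C)C(C)C)ccc1C#N | intermediate
10 | 2-{[(3R)-2-[(tert-butyldimethylsilyl)oxy]-6-hydroxy-2-methylhexan-3-yl]oxy}-4-[(triisopropylsilyl)oxy]benzonitrile | OCCC[C@H](C(C)(C)O[Si](C)(C)C(C)(C)C)Oc1cc(O[Si](C(C)C)(C(C)C)C(C)C)ccc1C#N | intermediate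
11 | (4R)-5-[(tert-butyldimethylsilyl)oxy]-4-{2-cyano-5-[(triisopropylsilyl)oxy]phenoxy}-5-methylhexanal | O=CCC[C@H](C(C)(C)O[Si](C)(C)C(C)(C)C)Oc1cc(O[Si](C(C)C)(C(C)C)C(C)C)ccc1C#N | intermediate
12 | (4R)-5-[(tert-butyldimethylsilyl)oxy]-4-{2-cyano-5-[(triisopropylsilyl)oxy]phenoxy}-5-methylhexanoic acid | OC(=O)CC[C@H](C(C)(C)O[Si](C)(C)C(C)(C)C)Oc1cc(O[Si](C(C)C)(C(C)C)C(C)C)ccc1C#N | intermediate
13 | tert-butyl (4R)-5-[(tert-butyldimethylsilyl)oxy]-4-{2-cyano-5-[(triisopropylsilyl)oxy]phenoxy}-5-methylhexanoate | CC(C)(C)OC(=O)CC[C@H](C(C)(C)O[Si](C)(C)C(C)(C)C)Oc1cc(O[Si](C(C)C)(C(C)C)C(C)C)ccc1C#N | intermediate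
14 | tert-butyl (2R)-5-amino-2-{2-[(tert-butyldimethylsilyl)oxy]propan-2-yl}-8-[(triisopropylsilyl)oxy]-2,3-dihydro-1-benzoxepine-4-carboxylate | NC1=C(C(=O)OC(C)(C)C)C[C@H](C(C)(C)O[Si](C)(C)C(C)(C)C)Oc2cc(O[Si](C(C)C)(C(C)C)C(C)C)ccc12 | intermediate
15 | tert-butyl (2R)-2-{2-[(tert-butyldimethylsilyl)oxy]propan-2-yl}-5-oxo-8-[(triisopropylsilyl)oxy]-2,3,4,5-tetrahydro-1-benzoxepine-4-carboxylate | CC(C)(C)OC(=O)C1C[C@H](C(C)(C)O[Si](C)(C)C(C)(C)C)Oc2cc(O[Si](C(C)C)(C(C)C)C(C)C)ccc2C1=O | intermediate
16 | phloroglucinol (benzene-1,3,5-triol) | Oc1cc(O)cc(O)c1 | starting material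
17 | prenyl bromide (1-bromo-3-methylbut-2-ene) | CC(C)=CCBr | starting material
18 | 2-(3-methylbut-2-en-1-yl)benzene-1,3,5-triol | CC(C)=CCc1c(O)cc(O)cc1O | intermediate
19 | 2,4-bis(3-methylbut-2-en-1-yl)benzene-1,3,5-triol | CC(C)=CCc1c(O)cc(O)c(CC=C(C)C)c1O | intermediate
20 | (2R)-2-{2-[(tert-butyldimethylsilyl)oxy]propan-2-yl}-4-(oxomethylidene)-8-[(triisopropylsilyl)oxy]-3,4-dihydro-1-benzoxepin-5(2H)-one | O=C=C1C[C@H](C(C)(C)O[Si](C)(C)C(C)(C)C)Oc2cc(O[Si](C(C)C)(C(C)C)C(C)C)ccc2C1=O | intermediate
21 | 4-(2,4,6-trihydroxy-3,5-diprenylbenzoyl) derivative of the (2R)-benzoxepin-5-one (C-acylated 19; 1,3-diketone) | CC(C)=CCc1c(O)c(CC=C(C)C)c(O)c(C(=O)C2C[C@H](C(C)(C)O[Si](C)(C)C(C)(C)C)Oc3cc(O[Si](C(C)C)(C(C)C)C(C)C)ccc3C2=O)c1O | intermediate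
22 | 4'-O-triisopropylsilyl tertiary-O-tert-butyldimethylsilyl ether of the target | CC(C)=CCc1c(O)c(CC=C(C)C)c2oc3c(c(=O)c2c1O)C[C@H](C(C)(C)O[Si](C)(C)C(C)(C)C)Oc1cc(O[Si](C(C)C)(C(C)C)C(C)C)ccc1-3 | intermediate
23 | tertiary-O-tert-butyldimethylsilyl ether of the target (4'-OH free) | CC(C)=CCc1c(O)c(CC=C(C)C)c2oc3c(c(=O)c2c1O)C[C@H](C(C)(C)O[Si](C)(C)C(C)(C)C)Oc1cc(O)ccc1-3 | intermediate
24 | target CNP0328977.2, (R)-oxepinoflavone | CC(C)=CCc1c(O)c(CC=C(C)C)c2oc3c(c(=O)c2c1O)C[C@H](C(C)(C)O)Oc1cc(O)ccc1-3 | target

## Step count and least certain steps

Total: 12 steps. Longest linear sequence: 10 steps (steps 2 to 9, then 11 and 12, from 3).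

**Step 11 (key step).**
- What may go wrong: thermal isomerisation or chroman-type cyclisation of the ortho-prenylphenol units of 19 before C-acylation is complete; persistent O-acylation; loss of isobutene from the ester followed by decarboxylation; incomplete cyclodehydration of 21. The cause in each case is that the carbon nucleophile must compete at 180 °C with purely thermal pathways.
- Fallback: it sets out from 15 and 16 and comes back at 22. It keeps the same ring C closure but moves the prenyl groups to the end. 15 would be condensed with the heat-tolerant parent 16 in a classical neat melt to give the 5,7-dihydroxy oxepinoflavone bis-silyl ether F1. Allyl bromide and K2CO3 in acetone would give the 5,7-bis(allyl) ether F2. Heating in N,N-diethylaniline would shift both allyl groups to carbon and give the 6,8-diallyl compound F3. Cross-metathesis with 2-methylbut-2-ene and the second-generation Grubbs catalyst would turn both allyl groups into prenyl groups and deliver 22.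

**Step 10.**
- What may go wrong: under- and over-alkylation, O-alkylation and geminal dialkylation with loss of aromaticity, because each C-alkylation makes the ring more nucleophilic. The outcome is a statistical mixture from which 19 has to be separated.
- Fallback: it sets out from 16 and comes back at 19. MOMCl and iPr2NEt would give 1,3,5-tris(methoxymethoxy)benzene F4. Lithiation between two ether groups with n-BuLi, transmetalation with CuI and alkylation with 17 would give the monoprenyl compound F5. A second identical cycle would give the 2,4-diprenyl tris-ether F6; the two remaining ring positions are equivalent, so only one isomer can form. Brief treatment with catalytic HCl in methanol at rt would release 19.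

**Step 4.**
- What may go wrong: transfer of the triisopropylsilyl group from the electron-poor aryl oxygen to the alkoxide, which would leave a phenoxide that no longer undergoes substitution; or arylation on the tertiary oxygen. Both are possible because the nucleophile is a hindered, strongly basic alkoxide.
- Fallback: it sets out from 1 and 6 and comes back at 7. 1 would be allylated (allyl bromide, K2CO3) to 4-(allyloxy)-2-fluorobenzonitrile F7, whose ether is inert to alkoxide. The same substitution with 6 would give the allyl-protected aryl ether F8. Pd(PPh3)4 and morpholine would remove the O-allyl group to give the phenol F9, and TIPSCl with imidazole would silylate the phenol selectively to 7.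

**Step 9.**
- What may go wrong: a slow seven-membered closure that lets intermolecular condensation compete; or loss of the tertiary silyl ether or the tert-butyl ester during the acidic hydrolysis of the enamine, since that hydrolysis needs a pH at which both are only kinetically stable.
- Fallback: it sets out from 13 and comes back at 15. iBu2AlH at −78 °C would reduce the nitrile selectively to the aldehyde F10 after hydrolysis of the aldimine. LiN(iPr)2 at −78 °C would close the ring by intramolecular aldol addition to the cyclic β-hydroxy ester F11. Dess–Martin periodinane would oxidise F11 to 15 without any acid.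

## Further compounds

F1 | step 11 | 5,7-dihydroxy oxepinoflavone bis-silyl ether without prenyl groups | Oc1cc(O)c2c(c1)oc1c(c2=O)C[C@H](C(C)(C)O[Si](C)(C)C(C)(C)C)Oc2cc(O[Si](C(C)C)(C(C)C)C(C)C)ccc2-1
F2 | step 11 | 5,7-bis(allyloxy) oxepinoflavone bis-silyl ether | C=CCOc1cc(OCC=C)c2c(c1)oc1c(c2=O)C[C@H](C(C)(C)O[Si](C)(C)C(C)(C)C)Oc2cc(O[Si](C(C)C)(C(C)C)C(C)C)ccc2-1
F3 | step 11 | 6,8-diallyl-5,7-dihydroxy oxepinoflavone bis-silyl ether | C=CCc1c(O)c(CC=C)c2oc3c(c(=O)c2c1O)C[C@H](C(C)(C)O[Si](C)(C)C(C)(C)C)Oc1cc(O[Si](C(C)C)(C(C)C)C(C)C)ccc1-3
F4 | step 10 | 1,3,5-tris(methoxymethoxy)benzene | COCOc1cc(OCOC)cc(OCOC)c1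
F5 | step 10 | 1,3,5-tris(methoxymethoxy)-2-(3-methylbut-2-en-1-yl)benzene | COCOc1cc(OCOC)c(CC=C(C)C)c(OCOC)c1
F6 | step 10 | 1,3,5-tris(methoxymethoxy)-2,4-bis(3-methylbut-2-en-1-yl)benzene | COCOc1cc(OCOC)c(CC=C(C)C)c(OCOC)c1CC=C(C)C
F7 | step 4 | 4-(allyloxy)-2-fluorobenzonitrile | C=CCOc1ccc(C#N)c(F)c1
F8 | step 4 | 4-(allyloxy)-2-{[(3R)-2-hydroxy-2-methylhex-5-en-3-yl]oxy}benzonitrile | C=CC[C@H](C(C)(C)O)Oc1cc(OCC=C)ccc1C#N
F9 | step 4 | 4-hydroxy-2-{[(3R)-2-hydroxy-2-methylhex-5-en-3-yl]oxy}benzonitrile | C=CC[C@H](C(C)(C)O)Oc1cc(O)ccc1C#N
F10 | step 9 | tert-butyl (4R)-5-[(tert-butyldimethylsilyl)oxy]-4-{2-formyl-5-[(triisopropylsilyl)oxy]phenoxy}-5-methylhexanoate | CC(C)(C)OC(=O)CC[C@H](C(C)(C)O[Si](C)(C)C(C)(C)C)Oc1cc(O[Si](C(C)C)(C(C)C)C(C)C)ccc1C=O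
F11 | step 9 | tert-butyl (2R)-2-{2-[(tert-butyldimethylsilyl)oxy]propan-2-yl}-5-hydroxy-8-[(triisopropylsilyl)oxy]-2,3,4,5-tetrahydro-1-benzoxepine-4-carboxylate (diastereomer mixture at C4 and C5) | CC(C)(C)OC(=O)C1C[C@H](C(C)(C)O[Si](C)(C)C(C)(C)C)Oc2cc(O[Si](C(C)C)(C(C)C)C(C)C)ccc2C1O
A1 | alternative 1 | 5,7-bis(benzyloxy)-2-[2-hydroxy-4-(methoxymethoxy)phenyl]-3-iodo-4H-chromen-4-one | O=c1c(I)c(-c2ccc(OCOC)cc2O)oc2cc(OCc3ccccc3)cc(OCc3ccccc3)c12
A2 | alternative 1 | isoprene (2-methylbuta-1,3-diene) | C=CC(C)=C
A3 | alternative 1 | (R)-isopropenyl oxepinoflavone, 5,7-bis(benzyl) 4'-methoxymethyl ether | C(Oc1cc(OCc2ccccc2)c2c(c1)oc1c(c2=O)C[C@H](C(C)=C)Oc2cc(OCOC)ccc2-1)c1ccccc1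
A4 | alternative 2 | aldoxime of the ring B aldehyde carrying the (R)-ether chain that ends in the ring A aryl alkyne | COCOc1c(CC=C(C)C)c(OCOC)c(C#CC[C@H](C(C)(C)O)Oc2cc(OCOC)ccc2C=NO)c(OCOC)c1CC=C(C)C
A5 | alternative 2 | nitrile oxide derived from A4 | COCOc1c(CC=C(C)C)c(OCOC)c(C#CC[C@H](C(C)(C)O)Oc2cc(OCOC)ccc2C#[N+][O-])c(OCOC)c1CC=C(C)C
A6 | alternative 2 | isoxazole-fused (R)-benzoxepine carrying the protected ring A | COCOc1c(CC=C(C)C)c(OCOC)c(-c2onc3c2C[C@H](C(C)(C)O)Oc2cc(OCOC)ccc2-3)c(OCOC)c1CC=C(C)C
A7 | alternative 3 | 5,7-bis(allyloxy) (R)-oxepinoflavone 4'-methoxymethyl ether | C=CCOc1cc(OCC=C)c2c(c1)oc1c(c2=O)C[C@H](C(C)(C)O)Oc2cc(OCOC)ccc2-1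
A8 | alternative 3 | 6,8-diallyl-5,7-dihydroxy (R)-oxepinoflavone 4'-methoxymethyl ether | C=CCc1c(O)c(CC=C)c2oc3c(c(=O)c2c1O)C[C@H](C(C)(C)O)Oc1cc(OCOC)ccc1-3
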